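The pitfall in repeating this run is to take the first north-west reading for the top of the curve, and to treat base as a catalyst, which pushes the expected top later.

all flasks: substrate 0.098 M; gas 3.6 mM (held)

| charge | base | remark | time |
|---|---|---|---|
| north-west | 0.075 equiv (fed, over 2.0 h) | run made earlier |  |
| flask | 0.0500 equiv (fed, over 2.0 h) |  | 15 d |

north-west run (percent of the substrate charged)

| time / d | target / % |
|---|---|
| 0.625 | 30 |
| 1.25 | 20 |
| 2.08 | 15 |
| 2.50 | 11 |
| 3.00 | 9 |
| 4.00 | 6 |
| 5.00 | 3 |

(scatter of a reading: 1.5 percentage points)

- what was read earlier has a scatter of 1.5 percentage points, one standard deviation
- at the start none of the gas is in solution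
- no earlier run changes the charge of base; that part of a forecast is a guess

1. time up to 15 d at which target stands highest
2. the amount of target, in percent of the substrate charged, at that time
3. earliest time at which at least nineteen twentieths of that best amount are there, in d
4. latest time at which they still are, in d

I started from the tail. Between 0.625 d and 5.00 d, target in the north-west run fell from 30 % to 3 %, a decay constant of 0.526 d⁻¹. Run back to time zero at that rate, the line stood at 41.7 %. No reading caught the rise, so I took that figure, scatter included, as the height to expect.

The readings fell from the first one on, so the north-west top lay before 0.625 d. The weak link was how that time moves with base, since no earlier run changes its charge. A catalytic base would stretch that limit to 0.938 d.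

So I reforged the link with the balance of base: whatever is fed stands free or bound. The base charge as a concentration, c(base) fed, the ceiling on what it can bind one to one, is 4.90 mM, against 7.35 mM in the north-west run. If base binds something given off as substrate reacts, it holds the reaction back until that much is made, and the smaller charge brings the top forward. Scaling the north-west limit by the two charges, I committed to a top before 0.417 d.

The forecast put the top later than that and lower than my height, at 33 % at 0.5 d, open from 0.34 d to 0.85 d, and added: “The base dependence is a guess”.

The flask gave 42.6 % at 0.358 d, open from 0.308 d to 0.421 d.

    substrate + reagent + released group → target + 2 released group (k = 1800 M⁻² h⁻¹)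
    reagent + target → over-reaction product (k = 15.0 M⁻¹ h⁻¹)
    gas ⇌ reagent, rate k3*(csat - [reagent]) (kL = 180 h⁻¹)
    base + released group ⇌ salt, settled at all times (K = 9.90 × 10⁵ M⁻¹)
    target ⇌ isomer of the product (K = 1.60, k = 0.270 h⁻¹)
    substrate + reagent → target + released group (k = 9.30 M⁻¹ h⁻¹)

At 0.382 d, substrate in the flask had a half-life of 0.055 d by the step that takes released group (autocatalysis), far shorter than the 0.87 d by the step without it. At 0.358 d, c(base) stood at 0 % of its charge, c(salt) at 4.90 mM, equal to the 4.90 mM of the balance, and c(released group) at 0.0777 M. The neighbour flask, with 0.24 M of substrate and a best of 56.6 %, has a base charge of 12.0 mM, and at 15.0 d its c(salt) stood at 12.0 mM.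

The numbers in the tables were computed with made-up constants; the scatter is artificial.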